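(The numbers in the tables are simulated on assumed constants.)

If G leaves by two first-order steps and by a step of second order in G, the share of the charge reaching Q falls as the charge rises, while the amount of Q still grows. I assume this pattern for the flasks below.

| flask | G | E | remark | time |
|---|---|---|---|---|
| Wednesday's | 0.0016 M | 10 mM | run made earlier |  |
| Friday's | 0.022 M | 10 mM | run made earlier |  |
| midnight | 0.0030 M | 10.0 mM |  | 8.0 min |
| noon | 0.010 M | 10.0 mM |  | 8.0 min |
| dawn | 0.030 M | 10.0 mM |  | 8.0 min |

| run | time / min | Q / % | G / % |
|---|---|---|---|
| Wednesday's | 0.667 | 29.1 | 28.4 |
| Wednesday's | 2.00 | 40.4 | 3.4 |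
| Wednesday's | 4.00 | 42.7 | 1.1 |
| Wednesday's | 6.00 | 42.3 | 0.1 |
| Wednesday's | 8.00 | 41.6 | 0 |
| Friday's | 0.667 | 11.3 | 6.2 |
| Friday's | 1.33 | 13.0 | 1.4 |
| Friday's | 2.50 | 13.5 | 0.6 |
| Friday's | 4.00 | 14.0 | 0 |
| Friday's | 8.00 | 13.8 | 0 |

(standard deviation of a reading: 0.5 percentage points)

- percentages count the G that a species holds: one Z counts as two
- percentages count the G that a species holds: one L counts as three
- on the list of suspects stand: G + Z -> L; G -> Q; G + E -> X; 2 G -> Z
- "hardly changes" means that all values lie within two and a half points (for a concentration: within two and a half percent of the largest)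

- amount of Q at the end, in percent of the G charged for midnight, noon, dawn, in this order
- how that number moves from the first to the last of them (rises, then falls / falls all the way / rises all the way / falls, then rises / hardly changes)

These two trends give a bracket. Wednesday's plateau reads 42.7% and Friday's 14.0%. Midnight lies below Wednesday's share and above Wednesday's amount of Q spread over midnight's charge, 22.8%. Noon lies above Friday's share and below Friday's amount spread over noon's charge, 30.8%. Dawn lies below Friday's share and above Friday's amount spread over dawn's charge, 10.3%.

To tighten this, I use the first G readings. As a simplification I hold E at its charge, so that G + E → X counts as pseudo-first-order, and I leave G + Z → L out. At 0.667 min, the reciprocal of the fraction of G left is a first-order part, equal in both runs, plus a second-order part proportional to the charge. Wednesday's second-order part reads 0.989, and the first-order rate reads 1.39 min⁻¹. Together they give 2.48 mM for the charge at which, at the start, the step of two G to Z uses G as fast as the two first-order steps together: the crossover charge.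

With x the charge over the crossover charge, the fraction of G leaving by first-order steps is ln(1+x)/x. G reads 0% at 8.00 min on Wednesday, so I reckon to the end of G. Wednesday's plateau then gives Q a selectivity factor of 0.553 within that fraction. Friday's plateau was not used for this, and the rule puts it at 14.3%. My reckoning gives 36.3%, 22.2% and 11.8%, each inside its bracket.

The forecast gives 35.5%, 21.5% and 11.5%, also inside the brackets, so its Q falls all the way, and it says “Q falls steadily”.

The flask gives 36.5%, 22.4% and 11.0%: Q falls all the way.

    G + Z → L (k = 1.80 M⁻¹ s⁻¹)
    G → Q (k = 0.0130 s⁻¹)
    G + E → X (k = 1.20 M⁻¹ s⁻¹)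
    2 G → Z (k = 4.00 M⁻¹ s⁻¹)

At dawn the charge is 12.1 times the crossover charge as I read it from the runs, and the step of two G to Z is the main reason Q is small: without that step, dawn's Q goes from 11.0% to 71.2%. By that reading the first-order fraction at dawn comes to 21.3%, and at 8.00 min dawn's Q and X together hold 19.8%. For midnight the same reading gives a fraction of 65.5%. At 8.00 min midnight's Q and X together hold 68.6%.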